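- Late in both earlier runs, Q still reads what it read early: on average 85.2% in Sunday's and 54.5% in Saturday's.

| flask | Q | G | D | remark | time |
|---|---|---|---|---|---|
| Sunday's | 1 M | 0.25 equiv | 2 equiv | run made earlier |  |
| Saturday's | 1 M | 1 equiv | 2 equiv | run made earlier |  |
| flask | 1.0 M | 0.500 equiv | 2.00 equiv |  | 6.0 h |

| run | time / h | Q / % | E / % |
|---|---|---|---|
| Sunday's | 0.500 | 85 | 4 |
| Sunday's | 1.33 | 84 | 1 |
| Sunday's | 2.50 | 86 | 6 |
| Sunday's | 4.00 | 85 | 2 |
| Sunday's | 6.00 | 87 | 1 |
| Sunday's | 8.00 | 84 | 2 |
| Saturday's | 1.33 | 57 | 7 |
| Saturday's | 2.50 | 52 | 5 |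
| Saturday's | 4.00 | 55 | 9 |
| Saturday's | 5.00 | 57 | 9 |
| Saturday's | 6.00 | 55 | 7 |
| Saturday's | 8.00 | 51 | 9 |

(each reading ± 2 percentage points)

* which holds at 6.0 h: what has brought the reaction to rest, or that it has not come to rest (it is still moving / all of Q has reacted / forward and back rates have come level / G has run out first)
* how much of the Q has reacted by 6.0 h
* how much E there is at 6.0 h, in percent of the Q charged

- the reaction counts as stopped when no species that holds the Q changes by six tenths of a point or more over the second half of the time

- Counting one G per Q, Sunday's run keeps 0.102 equiv of G and Saturday's 0.545 equiv, so I see Q and G both left over, and I read a balance, not a shortage.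
- Work in powers of ten: take the logarithm of Q reacted over Q left, then subtract the logarithm of G left in equivalents. Sunday's run gives 0.234 and Saturday's 0.185.
- Their mean, 0.210, is the rest figure, the logarithm of an apparent equilibrium constant, and it stands for a factor of 1.62.
- For the new flask, guess 25.0% of Q reacted, half the G charge. The factor answers 28.8%. Midway, 26.9%, it answers 27.2%, and I commit to that.
- The weak link is Sunday's G left, a remainder of readings scattered by 2 percentage points. Solved exactly, Sunday's figure gives 27.7% and Saturday's gives 26.5%, which lie 1.2 points apart.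
- Saturday's E averages 16.8% of the Q reacted, so I expect 4.57% E.
- The forecast, near mine without being mine, says forward and back rates have come level, with 27.3% reacted and 4.7% E, on the ground that “An equilibrium fits instead”.

- In the new flask at 6.0 h, forward and back rates have come level, with 27.7% of Q reacted and 3.23% E.

    X + G ⇌ D + E (K = 2.20, k = 0.00157 L mol⁻¹ s⁻¹)
    Q + G ⇌ D + X (K = 4.77, k = 0.00189 L mol⁻¹ s⁻¹)
    E + G ⇌ D + J (K = 9.00, k = 0.00246 L mol⁻¹ s⁻¹)

- For its conversion to sit 5 points away from this, with the other amounts and the time held, G has to go down to 0.389 equiv or up to 0.622 equiv. Now take the rest figure to the neighbouring flask with 0.200 equiv of G, the rest of the recipe unchanged: it foretells 11.8% reacted, and that flask holds 12.8%.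

The readings were computed from invented constants, noise included.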